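**Strategy.** The coumarin is cut at C4–C4a, the bond between the methine carbon of ring B and the ring A carbon flanked by the oxygen-bearing C5 and C8a. An aryl arylacetate is aminomethylenated, and mild acid then closes ring B in one operation: the enamine carbon becomes an iminium at C4, ring A attacks it through C4a, and dimethylamine leaves to aromatise the pyranone. The step exploits the symmetry of ring A about the C6–C8a axis: with the prenyl group on C6 and identical MOM ethers on O5 and O7, both carbons ortho to the ester oxygen are the same, so no regiochemistry arises. O5 and O7 are told apart only afterwards, by methylation of the C7 hydroxyl.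

Key step: step 8

**Remarks**
- Coumarin numbering is used. Ring A is the benzo ring (C4a to C8a), ring B the pyranone ring, ring C the 3-aryl ring (primed locants). Prenyl = 3-methylbut-2-en-1-yl, MOM = methoxymethyl, TIPS = triisopropylsilyl.
- The target has no stereocentre.
- Assumption: in diol 17 the C7 hydroxyl is taken to be the more acidic and less hindered of the two free hydroxyls. This is a structural argument, not a measured value.
- Design choices: the C4 carbon is introduced with DMF di-tert-butyl acetal, which releases only tert-butanol and so spares the aryl ester from aminolysis. Both ring C oxygens carry TIPS groups, so O2' cannot close onto C2 or C4.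

**Route**

Step 1
Reactants: 1 phloroglucinol (benzene-1,3,5-triol)
Product: 2 5-(triisopropylsilyloxy)benzene-1,3-diol
Conditions: TIPSCl (1 equiv), 1 (3 equiv), imidazole, DMF, 0 °C to rt; excess 1 removed by aqueous wash
Reagents that add atoms: triisopropylsilyl chloride, CC(C)[Si](Cl)(C(C)C)C(C)C
Why: Statistical monosilylation of a symmetric triol, in which the excess of cheap triol and the bulk of the silyl group should hold back a second silylation.

Step 2
Reactants: 2 5-(triisopropylsilyloxy)benzene-1,3-diol
Product: 3 1,3-bis(methoxymethoxy)-5-(triisopropylsilyloxy)benzene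
Conditions: MOMCl, i-Pr2NEt, CH2Cl2, 0 °C to rt
Reagents that add atoms: chloromethyl methyl ether, COCCl
Why: O-alkylation of both phenols with an alpha-chloro ether under amine base, conditions that should leave the aryl silyl ether in place because no free phenoxide is formed.

Step 3
Reactants: 3 1,3-bis(methoxymethoxy)-5-(triisopropylsilyloxy)benzene; 4 prenyl bromide (1-bromo-3-methylbut-2-ene)
Product: 7 1,3-bis(methoxymethoxy)-2-(3-methylbut-2-en-1-yl)-5-(triisopropylsilyloxy)benzene, via aryllithium 5 (not isolated), via arylcopper 6 (not isolated)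
Conditions: n-BuLi, THF, 0 °C; CuI (copper iodide, 1 equiv), −30 °C; 4, −30 °C to rt
Reagents that add atoms: none
Why: Directed ortho-metalation should occur at the carbon flanked by two MOM ethers (the bulky silyloxy group directs poorly), and transmetalation to copper should make the allylic bromide react at its primary carbon (SN2, not SN2').

Step 4
Reactants: 7 1,3-bis(methoxymethoxy)-2-(3-methylbut-2-en-1-yl)-5-(triisopropylsilyloxy)benzene
Product: 8 3,5-bis(methoxymethoxy)-4-(3-methylbut-2-en-1-yl)phenol
Conditions: Bu4NF, AcOH, THF, 0 °C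
Reagents that add atoms: none
Why: Fluoride-induced desilylation of an aryl silyl ether, which should touch neither the MOM ethers nor the prenyl group.

Step 5
Reactants: 9 2,4-dihydroxyphenylacetic acid
Product: 11 2-[2,4-bis(triisopropylsilyloxy)phenyl]acetic acid, via tris-TIPS silyl ester 10 (not isolated)
Conditions: TIPSCl (3.5 equiv), imidazole, DMF, rt to 40 °C; then AcOH–THF–H2O (3:1:1), 40 °C
Reagents that add atoms: triisopropylsilyl chloride, CC(C)[Si](Cl)(C(C)C)C(C)C
Why: Exhaustive silylation followed by selective hydrolysis of the silyl ester, which is far more labile to aqueous acid than the two aryl silyl ethers, and the cap on O2 prevents lactonisation to a benzofuranone.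

Step 6
Reactants: 8 3,5-bis(methoxymethoxy)-4-(3-methylbut-2-en-1-yl)phenol; 11 2-[2,4-bis(triisopropylsilyloxy)phenyl]acetic acid
Product: 12 3,5-bis(methoxymethoxy)-4-(3-methylbut-2-en-1-yl)phenyl 2-[2,4-bis(triisopropylsilyloxy)phenyl]acetate
Conditions: DCC, DMAP (cat.), CH2Cl2, 0 °C to rt
Reagents that add atoms: none
Why: Steglich esterification of a phenol whose hydroxyl has hydrogen on both ortho carbons and should therefore acylate readily.

Step 7
Reactants: 12 3,5-bis(methoxymethoxy)-4-(3-methylbut-2-en-1-yl)phenyl 2-[2,4-bis(triisopropylsilyloxy)phenyl]acetate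
Product: 13 3,5-bis(methoxymethoxy)-4-(3-methylbut-2-en-1-yl)phenyl (E)-3-(dimethylamino)-2-[2,4-bis(triisopropylsilyloxy)phenyl]prop-2-enoate
Conditions: Me2NCH(Ot-Bu)2 (3 equiv), toluene, 70 °C
Reagents that add atoms: N,N-dimethylformamide di-tert-butyl acetal, CN(C)C(OC(C)(C)C)OC(C)(C)C
Why: Aminomethylenation of the doubly activated CH2 group by a formamide acetal, chosen because it releases only hindered tert-butanol, so the aryl ester should survive, and expected to give the (E)-enamine with the amino group trans to the ester.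

Step 8
Reactants: 13 3,5-bis(methoxymethoxy)-4-(3-methylbut-2-en-1-yl)phenyl (E)-3-(dimethylamino)-2-[2,4-bis(triisopropylsilyloxy)phenyl]prop-2-enoate
Product: 16 5,7-bis(methoxymethoxy)-6-(3-methylbut-2-en-1-yl)-3-[2,4-bis(triisopropylsilyloxy)phenyl]-2H-chromen-2-one, via iminium acetate 14 (not isolated), via 4-(dimethylamino)-3,4-dihydrocoumarin 15 (not isolated)
Conditions: AcOH–toluene (1:3), 80 °C, N2
Reagents that add atoms: none
Why: Proposed new method: acetic acid should protonate the enamine at C3 to give an iminium ion at C4, which the aryl ester holds over ring A once it turns into its s-trans rotamer; C4a, ortho to one MOM ether and para to the other, attacks it in a Friedel–Crafts (Mannich-type) substitution, and the 4-amino-dihydrocoumarin loses dimethylamine through its acidic C3–H to give the aromatic pyranone. The closest known reactions are the Pechmann condensation, the acid cyclisation of aryl beta-keto esters to coumarins and the acid cyclisation of enaminones to chromones, none of which uses an ester-tethered enamine in this way. Ring B closes in a 6-exo-trig mode with respect to the C=N bond, with the arene bond C4a–C8a inside the new ring. No stereocentre remains, since C3 and C4 of the intermediates become sp2 on elimination. The selectivity needed is regiochemistry on ring A, and the substrate removes it because both carbons ortho to the ester oxygen are equivalent by the mirror plane through C6 and C8a. Chemoselectivity should come from the weak acid, which spares the MOM ethers and the prenyl group, and from the silyl cap on O2', which blocks closure to a benzofuran.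

Step 9
Reactants: 16 5,7-bis(methoxymethoxy)-6-(3-methylbut-2-en-1-yl)-3-[2,4-bis(triisopropylsilyloxy)phenyl]-2H-chromen-2-one
Product: 17 5,7-dihydroxy-6-(3-methylbut-2-en-1-yl)-3-[2,4-bis(triisopropylsilyloxy)phenyl]-2H-chromen-2-one
Conditions: conc. HCl (cat.), MeOH–THF, 40 °C
Reagents that add atoms: none
Why: Acid-catalysed acetal exchange of the two MOM ethers with methanol, mild enough that the acid-resistant aryl TIPS ethers should stay and the prenyl group should not close onto a neighbouring hydroxyl.

Step 10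
Reactants: 17 5,7-dihydroxy-6-(3-methylbut-2-en-1-yl)-3-[2,4-bis(triisopropylsilyloxy)phenyl]-2H-chromen-2-one
Product: 18 5-hydroxy-7-methoxy-6-(3-methylbut-2-en-1-yl)-3-[2,4-bis(triisopropylsilyloxy)phenyl]-2H-chromen-2-one
Conditions: MeI (1.05 equiv), K2CO3 (1.1 equiv), acetone, 0 °C to rt
Reagents that add atoms: iodomethane, CI
Why: Williamson methylation with one equivalent of base, expected at O7 because that hydroxyl is para-conjugated to the lactone and has one free ortho position, whereas O5 is shielded by the prenyl group and the peri C4–H.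

Step 11
Reactants: 18 5-hydroxy-7-methoxy-6-(3-methylbut-2-en-1-yl)-3-[2,4-bis(triisopropylsilyloxy)phenyl]-2H-chromen-2-one
Product: 19 3-(2,4-dihydroxyphenyl)-5-hydroxy-7-methoxy-6-(3-methylbut-2-en-1-yl)-2H-chromen-2-one (target)
Conditions: Bu4NF, AcOH, THF, 0 °C
Reagents that add atoms: none
Why: Fluoride-induced cleavage of both aryl silyl ethers, buffered with acetic acid so that the lactone and the electron-rich phenols should not suffer from base.

**Compound list**

1 | phloroglucinol (benzene-1,3,5-triol) | Oc1cc(O)cc(O)c1 | starting material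
2 | 5-(triisopropylsilyloxy)benzene-1,3-diol | Oc1cc(O)cc(O[Si](C(C)C)(C(C)C)C(C)C)c1 | intermediate
3 | 1,3-bis(methoxymethoxy)-5-(triisopropylsilyloxy)benzene | COCOc1cc(OCOC)cc(O[Si](C(C)C)(C(C)C)C(C)C)c1 | intermediate
4 | prenyl bromide (1-bromo-3-methylbut-2-ene) | CC(C)=CCBr | starting material
5 | [2,6-bis(methoxymethoxy)-4-(triisopropylsilyloxy)phenyl]lithium (aryllithium, not isolated) | [Li]c1c(OCOC)cc(O[Si](C(C)C)(C(C)C)C(C)C)cc1OCOC | intermediate
6 | [2,6-bis(methoxymethoxy)-4-(triisopropylsilyloxy)phenyl]copper (arylcopper, not isolated) | [Cu]c1c(OCOC)cc(O[Si](C(C)C)(C(C)C)C(C)C)cc1OCOC | intermediate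
7 | 1,3-bis(methoxymethoxy)-2-(3-methylbut-2-en-1-yl)-5-(triisopropylsilyloxy)benzene | COCOc1cc(O[Si](C(C)C)(C(C)C)C(C)C)cc(OCOC)c1CC=C(C)C | intermediate
8 | 3,5-bis(methoxymethoxy)-4-(3-methylbut-2-en-1-yl)phenol | COCOc1cc(O)cc(OCOC)c1CC=C(C)C | intermediate
9 | 2,4-dihydroxyphenylacetic acid | OC(=O)Cc1ccc(O)cc1O | starting material
10 | triisopropylsilyl 2-[2,4-bis(triisopropylsilyloxy)phenyl]acetate (tris-TIPS silyl ester, not isolated) | O=C(Cc1ccc(O[Si](C(C)C)(C(C)C)C(C)C)cc1O[Si](C(C)C)(C(C)C)C(C)C)O[Si](C(C)C)(C(C)C)C(C)C | intermediate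
11 | 2-[2,4-bis(triisopropylsilyloxy)phenyl]acetic acid | OC(=O)Cc1ccc(O[Si](C(C)C)(C(C)C)C(C)C)cc1O[Si](C(C)C)(C(C)C)C(C)C | intermediate
12 | 3,5-bis(methoxymethoxy)-4-(3-methylbut-2-en-1-yl)phenyl 2-[2,4-bis(triisopropylsilyloxy)phenyl]acetate | COCOc1cc(OC(=O)Cc2ccc(O[Si](C(C)C)(C(C)C)C(C)C)cc2O[Si](C(C)C)(C(C)C)C(C)C)cc(OCOC)c1CC=C(C)C | intermediate
13 | 3,5-bis(methoxymethoxy)-4-(3-methylbut-2-en-1-yl)phenyl (E)-3-(dimethylamino)-2-[2,4-bis(triisopropylsilyloxy)phenyl]prop-2-enoate | CN(C)/C=C(/C(=O)Oc1cc(OCOC)c(CC=C(C)C)c(OCOC)c1)c1ccc(O[Si](C(C)C)(C(C)C)C(C)C)cc1O[Si](C(C)C)(C(C)C)C(C)C | intermediate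
14 | iminium acetate formed by protonation of 13 at C3 (racemic at C3, not isolated) | C[N+](C)=CC(C(=O)Oc1cc(OCOC)c(CC=C(C)C)c(OCOC)c1)c1ccc(O[Si](C(C)C)(C(C)C)C(C)C)cc1O[Si](C(C)C)(C(C)C)C(C)C.CC(=O)[O-] | intermediate
15 | 4-(dimethylamino)-5,7-bis(methoxymethoxy)-6-(3-methylbut-2-en-1-yl)-3-[2,4-bis(triisopropylsilyloxy)phenyl]-3,4-dihydro-2H-chromen-2-one (racemic mixture of diastereomers at C3 and C4, not isolated) | CN(C)C1C(c2ccc(O[Si](C(C)C)(C(C)C)C(C)C)cc2O[Si](C(C)C)(C(C)C)C(C)C)C(=O)Oc2cc(OCOC)c(CC=C(C)C)c(OCOC)c21 | intermediate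
16 | 5,7-bis(methoxymethoxy)-6-(3-methylbut-2-en-1-yl)-3-[2,4-bis(triisopropylsilyloxy)phenyl]-2H-chromen-2-one | COCOc1cc2oc(=O)c(-c3ccc(O[Si](C(C)C)(C(C)C)C(C)C)cc3O[Si](C(C)C)(C(C)C)C(C)C)cc2c(OCOC)c1CC=C(C)C | intermediate
17 | 5,7-dihydroxy-6-(3-methylbut-2-en-1-yl)-3-[2,4-bis(triisopropylsilyloxy)phenyl]-2H-chromen-2-one | Oc1cc2oc(=O)c(-c3ccc(O[Si](C(C)C)(C(C)C)C(C)C)cc3O[Si](C(C)C)(C(C)C)C(C)C)cc2c(O)c1CC=C(C)C | intermediate
18 | 5-hydroxy-7-methoxy-6-(3-methylbut-2-en-1-yl)-3-[2,4-bis(triisopropylsilyloxy)phenyl]-2H-chromen-2-one | COc1cc2oc(=O)c(-c3ccc(O[Si](C(C)C)(C(C)C)C(C)C)cc3O[Si](C(C)C)(C(C)C)C(C)C)cc2c(O)c1CC=C(C)C | intermediate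
19 | 3-(2,4-dihydroxyphenyl)-5-hydroxy-7-methoxy-6-(3-methylbut-2-en-1-yl)-2H-chromen-2-one | COc1cc2oc(=O)c(-c3ccc(O)cc3O)cc2c(O)c1CC=C(C)C | target

**Step count**

Total steps: 11. Longest linear sequence: 10 steps (steps 1 to 4, then 6 to 11). The ring C acid 11 is made in one step (step 5) and joins at step 6.

**Steps most likely to fail**

Step 8 (proposed new method). The iminium may form in too small an amount at a temperature the MOM ethers tolerate, or the ester may stay in its s-cis rotamer, so that hydrolysis of the enamine or cleavage of the ester outruns ring closure. The fallback builds C3–C4 last by known chemistry and sets out from phenol 8 and acid 11. Magnesium-mediated ortho-formylation of 8 (MgCl2, Et3N, paraformaldehyde, MeCN, reflux) should give 6-hydroxy-2,4-bis(methoxymethoxy)-3-(3-methylbut-2-en-1-yl)benzaldehyde F1 as the only isomer, because the two ortho carbons are equivalent. Steglich esterification of F1 with 11 (DCC, DMAP, CH2Cl2) should give 2-formyl-3,5-bis(methoxymethoxy)-4-(3-methylbut-2-en-1-yl)phenyl 2-[2,4-bis(triisopropylsilyloxy)phenyl]acetate F2. Treatment with 1,8-diazabicyclo[5.4.0]undec-7-ene should then close the ring by intramolecular Knoevenagel condensation (a Perkin-type coumarin synthesis) with loss of water. The fallback comes back to the route at coumarin 16.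

Step 7. Cleavage of the aryl ester may compete with C-formylation, either by alkoxide attack at the carbonyl group or by loss of the phenoxide from the enolate through a ketene. The fallback separates enolisation from amine delivery and sets out from ester 12. Kinetic enolisation (LiN(SiMe3)2, THF, −78 °C) and Claisen formylation with 2,2,2-trifluoroethyl formate should give the alpha-formyl ester, present as its hydrogen-bonded enol, 3,5-bis(methoxymethoxy)-4-(3-methylbut-2-en-1-yl)phenyl (Z)-3-hydroxy-2-[2,4-bis(triisopropylsilyloxy)phenyl]prop-2-enoate F3. Condensation with one equivalent of dimethylammonium acetate at rt (molecular sieves, toluene) should then give the enamine, since the formyl carbon is far more electrophilic than the ester carbon. The fallback comes back at enamino ester 13.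

Step 10. Site selectivity may be poor, with methylation at O5 or at both oxygens, and a wrong methylation cannot be undone. The fallback sets the selectivity in a reversible acyl-transfer step and sets out from diol 17. Acetylation (Ac2O, pyridine) should give 5,7-diacetoxy-6-(3-methylbut-2-en-1-yl)-3-[2,4-bis(triisopropylsilyloxy)phenyl]-2H-chromen-2-one F4. Thiolysis (PhSH, imidazole, N-methyl-2-pyrrolidone, 0 °C) should remove the acetate of the more acidic, less hindered C7 hydroxyl to give 5-acetoxy-7-hydroxy-6-(3-methylbut-2-en-1-yl)-3-[2,4-bis(triisopropylsilyloxy)phenyl]-2H-chromen-2-one F5. Material cleaved twice or at the wrong site is re-acetylated and recycled. Methylation of the only free hydroxyl under neutral Mitsunobu conditions (MeOH, PPh3, diisopropyl azodicarboxylate) should give 5-acetoxy-7-methoxy-6-(3-methylbut-2-en-1-yl)-3-[2,4-bis(triisopropylsilyloxy)phenyl]-2H-chromen-2-one F6. Mild methanolysis of the acetate (K2CO3 cat., MeOH, 0 °C) brings the fallback back at 18. Any silyl loss at this point is harmless because step 11 removes both silyl groups.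

**Further compounds**

F1 | step 8 | 6-hydroxy-2,4-bis(methoxymethoxy)-3-(3-methylbut-2-en-1-yl)benzaldehyde | O=Cc1c(O)cc(OCOC)c(CC=C(C)C)c1OCOC
F2 | step 8 | 2-formyl-3,5-bis(methoxymethoxy)-4-(3-methylbut-2-en-1-yl)phenyl 2-[2,4-bis(triisopropylsilyloxy)phenyl]acetate | O=Cc1c(OC(=O)Cc2ccc(O[Si](C(C)C)(C(C)C)C(C)C)cc2O[Si](C(C)C)(C(C)C)C(C)C)cc(OCOC)c(CC=C(C)C)c1OCOC
F3 | step 7 | 3,5-bis(methoxymethoxy)-4-(3-methylbut-2-en-1-yl)phenyl (Z)-3-hydroxy-2-[2,4-bis(triisopropylsilyloxy)phenyl]prop-2-enoate (enol of the alpha-formyl ester) | O/C=C(\C(=O)Oc1cc(OCOC)c(CC=C(C)C)c(OCOC)c1)c1ccc(O[Si](C(C)C)(C(C)C)C(C)C)cc1O[Si](C(C)C)(C(C)C)C(C)C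
F4 | step 10 | 5,7-diacetoxy-6-(3-methylbut-2-en-1-yl)-3-[2,4-bis(triisopropylsilyloxy)phenyl]-2H-chromen-2-one | CC(=O)Oc1cc2oc(=O)c(-c3ccc(O[Si](C(C)C)(C(C)C)C(C)C)cc3O[Si](C(C)C)(C(C)C)C(C)C)cc2c(OC(C)=O)c1CC=C(C)C
F5 | step 10 | 5-acetoxy-7-hydroxy-6-(3-methylbut-2-en-1-yl)-3-[2,4-bis(triisopropylsilyloxy)phenyl]-2H-chromen-2-one | Oc1cc2oc(=O)c(-c3ccc(O[Si](C(C)C)(C(C)C)C(C)C)cc3O[Si](C(C)C)(C(C)C)C(C)C)cc2c(OC(C)=O)c1CC=C(C)C
F6 | step 10 | 5-acetoxy-7-methoxy-6-(3-methylbut-2-en-1-yl)-3-[2,4-bis(triisopropylsilyloxy)phenyl]-2H-chromen-2-one | COc1cc2oc(=O)c(-c3ccc(O[Si](C(C)C)(C(C)C)C(C)C)cc3O[Si](C(C)C)(C(C)C)C(C)C)cc2c(OC(C)=O)c1CC=C(C)C
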